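The route rests on cutting C2–C3 of the ten-membered carbocycle, a (Z,Z)-cyclodeca-1,6-diene (C4=C5, C9=C10) fused to the lactone ring at C6–C7. C2 is α to the C1 carbinol, a latent ketone cross-conjugated with C9=C10, and C3 is the allylic CH2 of C4=C5, so the bond is an enolate–π-allyl union. The key step cyclises a seco methyl ketone, as its silyl dienol ether, onto a C3 allylic carbonate with zerovalent palladium, with lactone, C8 ester and both alkenes already in place. The precursor comes from a dihydroxyacetone-derived butenolide (C3–C6, C15), a bromomethylbutenolide allylation of (Z)-3-iodobut-2-enal and a Stille acetyl equivalent; C1 reduction and desilylation finish.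

Key step: step 15

Remark on numbering: locants C1–C15 are those of the target's carbocycle (C1 carbinol, C4 bearing C15H2OH, C6 lactone oxygen, C8 ester oxygen, C10 bearing C14H3, C11=C13H2 and C12=O in the lactone). The target is (1S,6R,7R,8R,4E,9Z) with an (S)-2-methylbutanoate; the lactone is trans-fused.
Assumption: the (S,S)-ProPhenol/Me2Zn catalyst is taken to deliver the alkynyl group to the Si face of enal 8 (giving the 4R carbinol 10); if the facial sense is opposite, the (R,R)-ligand is used with no other change.

Step 1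
Reactants: 1 1,3-dihydroxyacetone (commercial dimer); 2 ethyl (triphenylphosphoranylidene)acetate
Product: 4 4-(hydroxymethyl)furan-2(5H)-one, via hydroxy ester 3 (not isolated)
Conditions: CH2Cl2, rt
Reagents that add atoms: none
Why: Wittig olefination gives enoate 3, whose two CH2OH groups are equivalent until the one cis to the ester lactonises; this should differentiate the C3 oxygen (ring) from the C15 oxygen (free OH) and fix C6 cis to C3 on the future C4=C5 bond.

Step 2
Reactants: 4 4-(hydroxymethyl)furan-2(5H)-one
Product: 5 4-(TBSO-methyl)furan-2(5H)-one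
Conditions: TBSCl, imidazole, DMF, 0 °C to rt
Reagents that add atoms: tert-butyldimethylsilyl chloride, CC(C)(C)[Si](C)(C)Cl
Why: routine silylation of the primary alcohol protects the C15 oxygen until the last step.

Step 3
Reactants: 5 silyl ether butenolide
Product: 7 (2E)-3-(TBSO-methyl)-N-methoxy-N-methyl-4-(TESO)but-2-enamide (amide carbonyl cis to CH2OTES), via hydroxy amide 6 (not isolated)
Conditions: MeNH(OMe)·HCl, AlMe3, CH2Cl2, 0 °C; Rochelle-salt work-up; then TESCl, imidazole, CH2Cl2, 0 °C
Reagents that add atoms: N,O-dimethylhydroxylamine hydrochloride, CNOC.Cl; chlorotriethylsilane, CC[Si](Cl)(CC)CC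
Why: Weinreb aminolysis of the lactone by the aluminium amide (acyl substitution; the β,β-disubstituted alkene resists conjugate addition) keeps the carbonyl cis to the released CH2OH, which is silylated at once to stop relactonisation.

Step 4
Reactants: 7 Weinreb amide
Product: 8 (2E)-3-(TBSO-methyl)-4-(TESO)but-2-enal (formyl group cis to CH2OTES)
Conditions: i-Bu2AlH, THF, −78 °C
Reagents that add atoms: none
Why: hydride reduction of a Weinreb amide stops at the aldehyde because the chelated tetrahedral intermediate collapses only on work-up.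

Step 5
Reactants: 8 enal; 9 methyl propiolate
Product: 10 methyl (4R,5E)-6-(TBSO-methyl)-4-hydroxy-7-(TESO)hept-5-en-2-ynoate
Conditions: Me2Zn, (S,S)-ProPhenol (10 mol %), Ph3PO (20 mol %), toluene, 4 °C
Reagents that add atoms: none
Why: ProPhenol–zinc catalysed asymmetric alkynylation of an enal; the ligand-controlled facial selectivity should set the future C6 stereocentre (R).

Step 6
Reactants: 10 hydroxy ynoate
Product: 12 (5S)-5-[(1E)-2-(TBSO-methyl)-3-(TESO)prop-1-en-1-yl]furan-2(5H)-one, via dienoate 11 (not isolated)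
Conditions: H2 (1 atm), Pd/CaCO3 (Pb-poisoned), quinoline, EtOAc, rt; then PPTS (cat.), CH2Cl2, rt
Reagents that add atoms: none
Why: Lindlar semihydrogenation gives the (Z)-γ-hydroxy enoate, which lactonises to the butenolide; the stereocentre is not touched (its descriptor changes only because of the priorities).

Step 7
Reactants: 12 butenolide
Product: 13 (5R)-3-(hydroxymethyl)-5-[(1E)-2-(TBSO-methyl)-3-(TESO)prop-1-en-1-yl]furan-2(5H)-one
Conditions: 37% aq. CH2O, PBu3 (20 mol %), THF, rt
Reagents that add atoms: formaldehyde, C=O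
Why: Morita–Baylis–Hillman α-hydroxymethylation of the butenolide (phosphine addition at C7, aldol with formaldehyde at C11, elimination) installs C13.

Step 8
Reactants: 13 hydroxymethyl butenolide
Product: 15 (5R)-3-(bromomethyl)-5-[(1E)-2-(TBSO-methyl)-3-(TESO)prop-1-en-1-yl]furan-2(5H)-one, via mesylate 14 (not isolated)
Conditions: MsCl, Et3N, CH2Cl2, −40 °C; then LiBr, THF, 0 °C
Reagents that add atoms: lithium bromide, [Li+].[Br-]
Why: mesylation followed by SN2 displacement with bromide converts the primary allylic alcohol into the allylic bromide without acid, so the silyl ethers survive.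

Step 9
Reactants: 16 but-2-yn-1-ol
Product: 17 (Z)-3-iodobut-2-en-1-ol
Conditions: NaAlH2(OCH2CH2OMe)2, THF, 0 °C to rt; then I2, −78 °C
Reagents that add atoms: iodine, [I][I]
Why: hydroxyl-directed trans-hydroalumination places aluminium on C3 cis to CH2OH and iodinolysis occurs with retention, which should give the (Z)-vinyl iodide (future C8 cis to the C10 substituent).

Step 10
Reactants: 17 (Z)-3-iodobut-2-en-1-ol
Product: 18 (Z)-3-iodobut-2-enal
Conditions: MnO2, CH2Cl2, rt, dark; used at once
Reagents that add atoms: none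
Why: MnO2 oxidises the allylic alcohol to the enal under neutral conditions that keep the alkene geometry.

Step 11
Reactants: 15 bromomethyl butenolide; 18 (Z)-3-iodobut-2-enal
Product: 19 α-methylene-γ-butyrolactone alcohol, (6R,7R,8R): C6 carries the (E)-CH=C(CH2OTBS)CH2OTES arm, C7 the (Z)-CH(OH)–CH=C(CH3)I group; C6/C7 trans; C8 epimeric to the target
Conditions: CrCl2 (nickel-free, 4 equiv), THF, 0 °C to rt; cold aq. NH4Cl work-up
Reagents that add atoms: none
Why: Nozaki–Hiyama allylation: the allylchromium from 15 reacts through its γ-carbon (C7) in a Zimmerman–Traxler chair on the ring face opposite the C6 substituent, which should give trans C6/C7 and, because the ring locks the allyl unit in the E-type geometry, the anti carbinol (C8 epimer, corrected in step 12); nickel-free divalent chromium leaves the vinyl iodide alone.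

Step 12
Reactants: 19 lactone alcohol; 20 (S)-2-methylbutanoic acid
Product: 21 C8 (S)-2-methylbutanoate, (6R,7S,8S) (spatial arrangement of the target; the letters differ because of the iodine)
Conditions: PPh3, DIAD, toluene, 0 °C to rt
Reagents that add atoms: none
Why: Mitsunobu esterification displaces the oxyphosphonium by the carboxylate in an SN2 step with inversion at C8, which should set the target configuration there; the acid stereocentre is not involved.

Step 13
Reactants: 21 vinyl iodide ester; 22 tributyl(1-ethoxyvinyl)stannane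
Product: 24 hydroxy enone, (6R,7R,8R): C10 now carries the acetyl group (C1, C2), C3 is a free CH2OH, via ethoxydiene 23 (not isolated)
Conditions: Pd2(dba)3, AsPh3, CuI, DMF, 40 °C; then AcOH–THF–H2O (3:1:1), rt
Reagents that add atoms: water, O
Why: Stille coupling with retention of the (Z) geometry introduces a masked acetyl group; mild acid hydrolyses the enol ether to the methyl ketone and removes the triethylsilyl ether while the primary TBS ether survives.

Step 14
Reactants: 24 hydroxy enone
Product: 25 C3 allylic methyl carbonate of 24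
Conditions: ClCO2Me, pyridine, CH2Cl2, 0 °C
Reagents that add atoms: methyl chloroformate, COC(Cl)=O
Why: acylation of the primary allylic alcohol gives the carbonate, the leaving group that zerovalent palladium ionises fastest and that releases its own base.

Step 15
Reactants: 25 seco methyl ketone carbonate
Product: 27 macrocyclic enone (C1 ketone; 6R,7R,8R; 4E,9Z; C15–OTBS), via silyl dienol ether 26 (not isolated)
Conditions: TMSOTf, Et3N, CH2Cl2, −20 °C; solvent exchange; then slow addition to Pd2(dba)3·CHCl3 (5 mol %), dppe (12 mol %), THF, 40 °C, 2 mM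
Reagents that add atoms: none
Why: Soft enolisation gives the cross-conjugated 2-silyloxydiene 26 (C2=C1(OSiMe3)–C10=C9); zerovalent palladium then ionises the primary allylic carbonate to the η3-allyl C3–C4–C5 with loss of CO2, the released methoxide desilylates 26, and the palladium enolate couples through C2 with the unsubstituted terminus C3. The closest known reaction is the Tsuji allylation of silyl enol ethers with allyl carbonates (the enol-silane form of the Tsuji–Trost reaction), here run intramolecularly at high dilution. The ten-membered carbocycle closes in the endo mode with respect to the allyl unit, so that C4=C5 ends inside the ring; attack at C5 (eight-membered ring, exo mode) is disfavoured by the substitution at that terminus. No stereocentre is formed (C2 and C3 are CH2); the cis-in-ring C4=C5 geometry should be carried over because the anti-configured allyl is trapped at C3 before it equilibrates, and C9=C10 is not involved. The step needs regiospecific nucleophilicity at C2, secured because the cross-conjugated enolate has no other carbon terminus, and chemoselective ionisation, secured because the carbonate ionises far faster than the secondary allylic carboxylates at C6 and C8. The trans-fused lactone and the two cis alkenes pre-bend the chain toward a nearly strain-free (Z,Z)-cyclodeca-1,6-diene, and the neutral conditions spare the methylene lactone and the ester.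

Step 16
Reactants: 27 macrocyclic enone
Product: 28 (1S)-allylic alcohol, C15 TBS ether of the target
Conditions: (R)-2-methyl-CBS-oxazaborolidine (30 mol %), catecholborane, toluene, −78 °C
Reagents that add atoms: none
Why: Corey–Bakshi–Shibata reduction: with the α-methylalkenyl carbon C10 as the large and the C2 methylene as the small ketone substituent, the (R)-catalyst should deliver hydride to the face that gives the (1S)-alcohol, 1,2-selectively and without touching the methylene lactone at −78 °C.

Step 17
Reactants: 28 silyl ether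
Product: 29 CNP0526758.1 (target)
Conditions: HF·pyridine, pyridine, THF, 0 °C to rt
Reagents that add atoms: none
Why: buffered fluoride desilylation frees the C15 alcohol under mildly acidic conditions that should avoid acyl migration from O8 to O1 and addition to the methylene lactone.

Compound list
1 | 1,3-dihydroxyacetone (commercial dimer) | OCC(=O)CO | starting material
2 | ethyl (triphenylphosphoranylidene)acetate | CCOC(=O)C=P(c1ccccc1)(c1ccccc1)c1ccccc1 | starting material
3 | ethyl 4-hydroxy-3-(hydroxymethyl)but-2-enoate | CCOC(=O)C=C(CO)CO | intermediate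
4 | 4-(hydroxymethyl)furan-2(5H)-one | O=C1C=C(CO)CO1 | intermediate
5 | 4-({[tert-butyl(dimethyl)silyl]oxy}methyl)furan-2(5H)-one | O=C1C=C(CO[Si](C)(C)C(C)(C)C)CO1 | intermediate
6 | (2E)-3-(TBSO-methyl)-4-hydroxy-N-methoxy-N-methylbut-2-enamide (carbonyl cis to CH2OH) | CON(C)C(=O)/C=C(\CO)CO[Si](C)(C)C(C)(C)C | intermediate
7 | (2E)-3-(TBSO-methyl)-N-methoxy-N-methyl-4-(TESO)but-2-enamide (carbonyl cis to CH2OTES) | CON(C)C(=O)/C=C(\CO[Si](CC)(CC)CC)CO[Si](C)(C)C(C)(C)C | intermediate
8 | (2E)-3-(TBSO-methyl)-4-(TESO)but-2-enal (formyl cis to CH2OTES) | O=C/C=C(\CO[Si](CC)(CC)CC)CO[Si](C)(C)C(C)(C)C | intermediate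
9 | methyl propiolate | C#CC(=O)OC | starting material
10 | methyl (4R,5E)-6-(TBSO-methyl)-4-hydroxy-7-(TESO)hept-5-en-2-ynoate | COC(=O)C#C[C@H](O)/C=C(\CO[Si](CC)(CC)CC)CO[Si](C)(C)C(C)(C)C | intermediate
11 | methyl (2Z,4S,5E)-6-(TBSO-methyl)-4-hydroxy-7-(TESO)hepta-2,5-dienoate | COC(=O)/C=C\[C@H](O)/C=C(\CO[Si](CC)(CC)CC)CO[Si](C)(C)C(C)(C)C | intermediate
12 | (5S)-5-[(1E)-2-(TBSO-methyl)-3-(TESO)prop-1-en-1-yl]furan-2(5H)-one | O=C1C=C[C@@H](/C=C(\CO[Si](CC)(CC)CC)CO[Si](C)(C)C(C)(C)C)O1 | intermediate
13 | (5R)-3-(hydroxymethyl)-5-[(1E)-2-(TBSO-methyl)-3-(TESO)prop-1-en-1-yl]furan-2(5H)-one | O=C1C(CO)=C[C@@H](/C=C(\CO[Si](CC)(CC)CC)CO[Si](C)(C)C(C)(C)C)O1 | intermediate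
14 | methanesulfonate of 13 | O=C1C(COS(C)(=O)=O)=C[C@@H](/C=C(\CO[Si](CC)(CC)CC)CO[Si](C)(C)C(C)(C)C)O1 | intermediate
15 | (5R)-3-(bromomethyl)-5-[(1E)-2-(TBSO-methyl)-3-(TESO)prop-1-en-1-yl]furan-2(5H)-one | O=C1C(CBr)=C[C@@H](/C=C(\CO[Si](CC)(CC)CC)CO[Si](C)(C)C(C)(C)C)O1 | intermediate
16 | but-2-yn-1-ol | CC#CCO | starting material
17 | (Z)-3-iodobut-2-en-1-ol | C/C(I)=C/CO | intermediate
18 | (Z)-3-iodobut-2-enal | C/C(I)=C/C=O | intermediate
19 | (6R,7R,8R) α-methylene lactone alcohol, C8 epimeric to the target, C10 iodide, C3–OTES, C15–OTBS | C=C1C(=O)O[C@H](/C=C(/CO[Si](C)(C)C(C)(C)C)CO[Si](CC)(CC)CC)[C@H]1[C@H](/C=C(\I)C)O | intermediate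
20 | (S)-2-methylbutanoic acid | CC[C@H](C)C(=O)O | starting material
21 | (6R,7S,8S) C8 (S)-2-methylbutanoate, C10 iodide, C3–OTES, C15–OTBS | C=C1C(=O)O[C@H](/C=C(/CO[Si](C)(C)C(C)(C)C)CO[Si](CC)(CC)CC)[C@H]1[C@@H](/C=C(\I)C)OC(=O)[C@@H](C)CC | intermediate
22 | tributyl(1-ethoxyvinyl)stannane | CCCC[Sn](CCCC)(CCCC)C(=C)OCC | starting material
23 | (6R,7R,8R) 2-ethoxydiene (C1 enol ether), C3–OTES, C15–OTBS | C=C1C(=O)O[C@H](/C=C(/CO[Si](C)(C)C(C)(C)C)CO[Si](CC)(CC)CC)[C@H]1[C@@H](/C=C(\C(=C)OCC)C)OC(=O)[C@@H](C)CC | intermediate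
24 | (6R,7R,8R) seco methyl ketone, C3–OH, C15–OTBS | C=C1C(=O)O[C@H](/C=C(/CO[Si](C)(C)C(C)(C)C)CO)[C@H]1[C@@H](/C=C(\C(C)=O)C)OC(=O)[C@@H](C)CC | intermediate
25 | (6R,7R,8R) seco methyl ketone, C3 methyl carbonate, C15–OTBS | C=C1C(=O)O[C@H](/C=C(/CO[Si](C)(C)C(C)(C)C)COC(=O)OC)[C@H]1[C@@H](/C=C(\C(C)=O)C)OC(=O)[C@@H](C)CC | intermediate
26 | trimethylsilyl dienol ether of 25 (C2=C1–OSiMe3) | C=C1C(=O)O[C@H](/C=C(/CO[Si](C)(C)C(C)(C)C)COC(=O)OC)[C@H]1[C@@H](/C=C(\C(=C)O[Si](C)(C)C)C)OC(=O)[C@@H](C)CC | intermediate
27 | (6R,7R,8R,4E,9Z) macrocyclic C1 ketone, C15–OTBS | C=C1C(=O)O[C@@H]2/C=C(/CO[Si](C)(C)C(C)(C)C)CCC(=O)/C(C)=C\[C@@H](OC(=O)[C@@H](C)CC)[C@@H]12 | intermediate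
28 | (1S,6R,7R,8R) C15 TBS ether of the target | C=C1C(=O)O[C@@H]2/C=C(/CO[Si](C)(C)C(C)(C)C)CC[C@H](O)/C(C)=C\[C@@H](OC(=O)[C@@H](C)CC)[C@@H]12 | intermediate
29 | CNP0526758.1 | C=C1C(=O)O[C@@H]2/C=C(/CO)CC[C@H](O)/C(C)=C\[C@@H](OC(=O)[C@@H](C)CC)[C@@H]12 | target

Total step count: 17. Longest linear sequence: 15 steps (steps 1–8 and 11–17); steps 9–10 form the short branch.

Steps most likely to fail

Step 15. Chain extension between two molecules may outrun ring closure, and the transient enolate may be lost by proton transfer, O-allylation or conjugate addition to the methylene lactone. The fallback sets out from 25 and returns at 27; it replaces the unstabilised enolate by a doubly stabilised carbon nucleophile in an outer-sphere Tsuji–Trost alkylation. The silyl dienol ether 26 (made from 25 as in step 15) is brominated with NBS in THF at −78 °C to the α-bromo ketone F1. Sodium benzenesulfinate in DMF then gives the β-keto sulfone F2. Pd(PPh3)4 and dppe in THF at high dilution, with the methoxide from the carbonate as the only base, should close C2–C3 to the macrocyclic β-keto sulfone F3 (mixture at C2). Aluminium amalgam in wet THF at 0 °C removes the sulfonyl group to give 27.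

Step 12. The activated C8 oxygen sits between the branched C7 and the cis-iodoalkene, so elimination toward the conjugated diene or attack at C10 may compete with clean SN2 inversion. The fallback sets out from 19 and returns at 21; it separates activation from displacement. MsCl and Et3N at −40 °C give the mesylate F4, which is displaced with inversion by caesium (S)-2-methylbutanoate F5 (from 20 and Cs2CO3) in DMF with 18-crown-6 at rt to give 21.

Step 16. Facial selectivity may be poor if the conformational bias of the ten-membered ring opposes the catalyst. The fallback sets out from 27 and returns at 28; it uses substrate control followed by inversion. Luche reduction (NaBH4, CeCl3·7H2O, MeOH, −78 °C) reduces the ketone 1,2-selectively from the face the ring exposes. If this gives the (1R)-alcohol F6, Mitsunobu reaction with chloroacetic acid (PPh3, DIAD) inverts C1 to the (1S)-chloroacetate F7, and thiourea with NaHCO3 in EtOH removes the chloroacetyl group selectively to give 28.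

Further compounds
F1 | step 15 | α-bromo ketone (C2–Br) of 25 | C=C1C(=O)O[C@H](/C=C(/CO[Si](C)(C)C(C)(C)C)COC(=O)OC)[C@H]1[C@@H](/C=C(\C(=O)CBr)C)OC(=O)[C@@H](C)CC
F2 | step 15 | β-keto sulfone (C2–SO2Ph) of 25 | C=C1C(=O)O[C@H](/C=C(/CO[Si](C)(C)C(C)(C)C)COC(=O)OC)[C@H]1[C@@H](/C=C(\C(=O)CS(=O)(=O)c1ccccc1)C)OC(=O)[C@@H](C)CC
F3 | step 15 | macrocyclic β-keto sulfone (2-phenylsulfonyl derivative of 27, both C2 epimers) | C=C1C(=O)O[C@@H]2/C=C(/CO[Si](C)(C)C(C)(C)C)CC(S(=O)(=O)c3ccccc3)C(=O)/C(C)=C\[C@@H](OC(=O)[C@@H](C)CC)[C@@H]12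
F4 | step 12 | C8 methanesulfonate of 19 | C=C1C(=O)O[C@H](/C=C(/CO[Si](C)(C)C(C)(C)C)CO[Si](CC)(CC)CC)[C@H]1[C@H](/C=C(\I)C)OS(C)(=O)=O
F5 | step 12 | caesium (S)-2-methylbutanoate | [Cs+].CC[C@H](C)C([O-])=O
F6 | step 16 | (1R)-epimer of 28 | C=C1C(=O)O[C@@H]2/C=C(/CO[Si](C)(C)C(C)(C)C)CC[C@@H](O)/C(C)=C\[C@@H](OC(=O)[C@@H](C)CC)[C@@H]12
F7 | step 16 | (1S)-chloroacetate of 28 | C=C1C(=O)O[C@@H]2/C=C(/CO[Si](C)(C)C(C)(C)C)CC[C@H](OC(=O)CCl)/C(C)=C\[C@@H](OC(=O)[C@@H](C)CC)[C@@H]12
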